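**Assumption:** compounds 1, 2, 4 and 11 are taken as commercial, as is the ligand (R)-t-BuPyOx [(R)-4-tert-butyl-2-(pyridin-2-yl)-4,5-dihydrooxazole]. Catalysts and ligands are not numbered. Discrete intermediates of tandem steps are numbered; catalyst-bound organometallic species are not.

**Target check:** the SMILES is (2S)-5-hydroxy-7-prenyloxy-8-prenylflavanone (prenyl = 3-methylbut-2-en-1-yl). C2 priorities are O1 > Ph > C3 > H, and the written chirality corresponds to S.

## Retrosynthetic overview

1. C2–Ph bond and the only stereocentre: late enantioselective conjugate phenylation of chromone 10 with PhB(OH)2 (new step).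
2. C8–prenyl bond: chelation-controlled para-Claisen–Cope shift of the 5-O-prenyl group of 5,7-bis(prenyloxy)chromone 7, which also frees the 5-OH.
3. Pyranone ring: enaminone annulation of acetophenone 3 with one carbon from DMF-DMA.
4. Both ether bonds: double O-prenylation of phloroacetophenone 1.
5. Ring order: the A ring is bought, the pyranone ring is formed in step 2, and the phenyl ring is attached last.

## Route

**Step 1**
Reactants: 1 2,4,6-trihydroxyacetophenone; 2 prenyl bromide
Product: 3 1-{2-hydroxy-4,6-bis[(3-methylbut-2-en-1-yl)oxy]phenyl}ethanone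
Conditions: 2 (2.2 equiv), K2CO3 (2.5 equiv), acetone, reflux, 12 h
Reagents that add atoms: prenyl bromide (1-bromo-3-methylbut-2-ene), CC(C)=CCBr
Why: Williamson etherification; the 4-OH and one ortho OH are alkylated, while the last OH is chelated to the ketone and stays free under K2CO3/acetone.

**Step 2**
Reactants: 3 1-{2-hydroxy-4,6-bis[(3-methylbut-2-en-1-yl)oxy]phenyl}ethanone; 4 N,N-dimethylformamide dimethyl acetal
Product: 7 5,7-bis[(3-methylbut-2-en-1-yl)oxy]-4H-chromen-4-one, via enaminone 5 (not isolated), via 2-(dimethylamino)chromanone 6 (not isolated)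
Conditions: Me2NCH(OMe)2 (2 equiv), PhMe, 100 °C; concentrate; then AcOH, 60 °C
Reagents that add atoms: N,N-dimethylformamide dimethyl acetal, COC(OC)N(C)C
Why: Enaminone route to chromones: amide-acetal condensation at the methyl ketone, then acid-promoted 6-endo oxa-Michael addition of the single free OH and elimination of dimethylamine, so the ring-closure regiochemistry is unambiguous.

**Step 3**
Reactants: 7 5,7-bis[(3-methylbut-2-en-1-yl)oxy]-4H-chromen-4-one
Product: 10 5-hydroxy-8-(3-methylbut-2-en-1-yl)-7-[(3-methylbut-2-en-1-yl)oxy]-4H-chromen-4-one, via ortho-dienone 8 (not isolated), via para-dienone 9 (not isolated)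
Conditions: Eu(fod)3 (10 mol%), NaHCO3, PhCl, 85 °C
Reagents that add atoms: none
Why: Europium-catalysed tandem aromatic Claisen/Cope (para-Claisen–Cope) rearrangement: Eu(III) chelated between C4=O and O5 activates only the peri prenyl ether ([3,3] to C6, [3,3] on to C8, then tautomerisation), while the unchelated 7-O-prenyl ether needs far higher temperature and stays.

**Step 4**
Reactants: 10 5-hydroxy-8-(3-methylbut-2-en-1-yl)-7-[(3-methylbut-2-en-1-yl)oxy]-4H-chromen-4-one; 11 phenylboronic acid
Product: 12 (2S)-5-hydroxy-8-(3-methylbut-2-en-1-yl)-7-[(3-methylbut-2-en-1-yl)oxy]-2-phenyl-2,3-dihydro-4H-chromen-4-one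
Conditions: Pd(OCOCF3)2 (10 mol%), (R)-t-BuPyOx (12 mol%), NH4PF6 (30 mol%), H2O (5 equiv), PhB(OH)2 (2 equiv), ClCH2CH2Cl, 40 °C; neutral work-up
Reagents that add atoms: phenylboronic acid, OB(O)c1ccccc1
Why: Proposed new method: enantioselective Pd(II)/(R)-t-BuPyOx conjugate phenylation of an unprotected 5-hydroxy, bis-prenylated chromone, in which transmetalation gives cationic (PyOx)Pd–Ph, the C2=C3 bond binds and undergoes enantiodetermining syn-carbopalladation placing Ph on C2 from the face away from the ligand tert-butyl group, and water protonates the Pd enolate faster than β-hydride elimination; the peri O–H···O=C hydrogen bond lowers the chromone LUMO and offsets the 7-alkoxy donor, the trisubstituted prenyl alkenes bind cationic Pd(II) much more weakly than the enone, and the non-basic medium avoids ring-opening of the 5-hydroxyflavanone; the (R)-ligand is chosen because the (S)-ligand gives (R)-3-aryl-3-methylcyclohexanones, a facial sense that maps onto (2R)-flavanones, so the (R)-ligand is predicted to give 2S (to be confirmed by CD or optical rotation); the closest known reaction type is the Pd/pyridine-oxazoline asymmetric conjugate addition of arylboronic acids to cyclic enones and to simple chromones without a free peri-OH or remote alkenes.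

## Compound list

1 | 2,4,6-trihydroxyacetophenone (phloroacetophenone) | CC(=O)c1c(O)cc(O)cc1O | starting material
2 | prenyl bromide (1-bromo-3-methylbut-2-ene) | CC(C)=CCBr | starting material
3 | 1-{2-hydroxy-4,6-bis[(3-methylbut-2-en-1-yl)oxy]phenyl}ethanone | CC(=O)c1c(O)cc(OCC=C(C)C)cc1OCC=C(C)C | intermediate
4 | N,N-dimethylformamide dimethyl acetal | COC(OC)N(C)C | starting material
5 | (E)-3-(dimethylamino)-1-{2-hydroxy-4,6-bis[(3-methylbut-2-en-1-yl)oxy]phenyl}prop-2-en-1-one (enaminone) | CN(C)/C=C/C(=O)c1c(O)cc(OCC=C(C)C)cc1OCC=C(C)C | intermediate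
6 | 2-(dimethylamino)-5,7-bis[(3-methylbut-2-en-1-yl)oxy]chroman-4-one (racemic aminal) | CN(C)C1CC(=O)c2c(OCC=C(C)C)cc(OCC=C(C)C)cc2O1 | intermediate
7 | 5,7-bis[(3-methylbut-2-en-1-yl)oxy]-4H-chromen-4-one | O=c1ccoc2cc(OCC=C(C)C)cc(OCC=C(C)C)c12 | intermediate
8 | 6-(2-methylbut-3-en-2-yl)-7-[(3-methylbut-2-en-1-yl)oxy]-6H-chromene-4,5-dione (racemic ortho-dienone) | O=C1C=COC2=C1C(=O)C(C(C)(C)C=C)C(OCC=C(C)C)=C2 | intermediate
9 | 8-(3-methylbut-2-en-1-yl)-7-[(3-methylbut-2-en-1-yl)oxy]-8H-chromene-4,5-dione (racemic para-dienone) | O=C1C=COC2=C1C(=O)C=C(OCC=C(C)C)C2CC=C(C)C | intermediate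
10 | 5-hydroxy-8-(3-methylbut-2-en-1-yl)-7-[(3-methylbut-2-en-1-yl)oxy]-4H-chromen-4-one | O=c1ccoc2c(CC=C(C)C)c(OCC=C(C)C)cc(O)c12 | intermediate
11 | phenylboronic acid | OB(O)c1ccccc1 | starting material
12 | (2S)-5-hydroxy-8-(3-methylbut-2-en-1-yl)-7-[(3-methylbut-2-en-1-yl)oxy]-2-phenyl-2,3-dihydro-4H-chromen-4-one | CC(C)=CCOc1cc(O)c2c(c1CC=C(C)C)O[C@H](c1ccccc1)CC2=O | target

## Summary

Total step count: 4. Longest linear sequence: 4 steps (1 → 3 → 7 → 10 → 12).

**Three steps most likely to fail**

**Step 4 (proposed new method).** Risks are Pd sequestration by the 5-hydroxy-4-keto chelating unit, interference by the prenyl alkenes, and low ee. The fallback sets out from 10 and comes back at 12, using known chemistry. A phenyl cuprate (PhMgBr, CuBr·SMe2, excess TMSCl, THF, −78 °C, with the first equivalent consumed by the 5-OH; mild acidic work-up) adds 1,4 to the chromone and gives the racemic flavanone F1. Preparative chiral HPLC on a polysaccharide carbamate phase then gives 12 and the (2R)-enantiomer F2. F2 is discarded and not recycled with base, because the ring-opened chalcone could reclose onto the other hydroxyl and give the 6-prenyl isomer.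

**Step 3.** Risks are a competing shift of the 7-O-prenyl ether or a stop at the ortho (C6, reverse-prenyl) product. The fallback sets out from 1 and comes back at 10, with only one allylic ether present during the rearrangement. TIPSCl and imidazole (1 equiv, DMF, 0 °C) silylate the unchelated 4-OH to give 1-[2,6-dihydroxy-4-(triisopropylsilyloxy)phenyl]ethanone F3. Mitsunobu etherification with prenol (PPh3, DIAD, THF) of one of the two equivalent hydroxyls gives the mono-prenyl ether F4. DMF-DMA and then AcOH, as in step 2, lead through the enaminone F5 and the aminal F6 to 5-prenyloxy-7-(triisopropylsilyloxy)chromone F7. The Eu(fod)3 rearrangement then passes through the ortho-dienone F8 and the para-dienone F9 to 5-hydroxy-8-prenyl-7-(triisopropylsilyloxy)chromone F10. CsF and prenyl bromide 2 in DMF (desilylative O-alkylation; the chelated 5-OH is left alone) give 10.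

**Step 1.** Risks are C-prenylation and over-alkylation of the phloroglucinol ring under carbonate. The fallback sets out from 1 and comes back at 3, splitting the double alkylation into two mechanistically different etherifications. One equivalent each of 2 and K2CO3 in acetone alkylates only the most acidic 4-OH and gives 1-{2,6-dihydroxy-4-[(3-methylbut-2-en-1-yl)oxy]phenyl}ethanone F11. A Mitsunobu reaction with prenol (PPh3, DIAD, THF, 0 °C) then etherifies one ortho hydroxyl without a phenoxide, so C-alkylation is avoided, and gives 3.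

## Further compounds

F1 | step 4 | (2RS)-5-hydroxy-8-(3-methylbut-2-en-1-yl)-7-[(3-methylbut-2-en-1-yl)oxy]-2-phenyl-2,3-dihydro-4H-chromen-4-one (racemate) | CC(C)=CCOc1cc(O)c2c(c1CC=C(C)C)OC(c1ccccc1)CC2=O
F2 | step 4 | (2R)-5-hydroxy-8-(3-methylbut-2-en-1-yl)-7-[(3-methylbut-2-en-1-yl)oxy]-2-phenyl-2,3-dihydro-4H-chromen-4-one | CC(C)=CCOc1cc(O)c2c(c1CC=C(C)C)O[C@@H](c1ccccc1)CC2=O
F3 | step 3 | 1-[2,6-dihydroxy-4-(triisopropylsilyloxy)phenyl]ethanone | CC(=O)c1c(O)cc(O[Si](C(C)C)(C(C)C)C(C)C)cc1O
F4 | step 3 | 1-{2-hydroxy-6-[(3-methylbut-2-en-1-yl)oxy]-4-(triisopropylsilyloxy)phenyl}ethanone | CC(=O)c1c(O)cc(O[Si](C(C)C)(C(C)C)C(C)C)cc1OCC=C(C)C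
F5 | step 3 | (E)-3-(dimethylamino)-1-{2-hydroxy-6-[(3-methylbut-2-en-1-yl)oxy]-4-(triisopropylsilyloxy)phenyl}prop-2-en-1-one | CN(C)/C=C/C(=O)c1c(O)cc(O[Si](C(C)C)(C(C)C)C(C)C)cc1OCC=C(C)C
F6 | step 3 | 2-(dimethylamino)-5-[(3-methylbut-2-en-1-yl)oxy]-7-(triisopropylsilyloxy)chroman-4-one (racemic) | CN(C)C1CC(=O)c2c(OCC=C(C)C)cc(O[Si](C(C)C)(C(C)C)C(C)C)cc2O1
F7 | step 3 | 5-[(3-methylbut-2-en-1-yl)oxy]-7-(triisopropylsilyloxy)-4H-chromen-4-one | O=c1ccoc2cc(O[Si](C(C)C)(C(C)C)C(C)C)cc(OCC=C(C)C)c12
F8 | step 3 | 6-(2-methylbut-3-en-2-yl)-7-(triisopropylsilyloxy)-6H-chromene-4,5-dione (racemic) | O=C1C=COC2=C1C(=O)C(C(C)(C)C=C)C(O[Si](C(C)C)(C(C)C)C(C)C)=C2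
F9 | step 3 | 8-(3-methylbut-2-en-1-yl)-7-(triisopropylsilyloxy)-8H-chromene-4,5-dione (racemic) | O=C1C=COC2=C1C(=O)C=C(O[Si](C(C)C)(C(C)C)C(C)C)C2CC=C(C)C
F10 | step 3 | 5-hydroxy-8-(3-methylbut-2-en-1-yl)-7-(triisopropylsilyloxy)-4H-chromen-4-one | O=c1ccoc2c(CC=C(C)C)c(O[Si](C(C)C)(C(C)C)C(C)C)cc(O)c12
F11 | step 1 | 1-{2,6-dihydroxy-4-[(3-methylbut-2-en-1-yl)oxy]phenyl}ethanone | CC(=O)c1c(O)cc(OCC=C(C)C)cc1O
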